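Watch the drain.

substrate 1.2 M; coupling partner 0.900 equiv; scavenger 1.00 equiv; capture agent 0.0600 M; time 25 min

1. part of the substrate that has reacted at 25 min
2. share of the unused coupling partner that is free and not bound as idle adduct, at 25 min

- released group is meant together with its idle adduct
- run time (flask): 25 min

    coupling partner + released group ⇌ idle adduct, settled at all times (K1 = 1.4 M⁻¹)
    open intermediate ⇌ target + released group (K2 = 8.1 M, k2 = 0.24 min⁻¹)
    open intermediate + capture agent → trapped intermediate (k3 = 0.18 M⁻¹ min⁻¹)
    substrate + coupling partner ⇌ open intermediate (K4 = 0.079 M⁻¹, k4 = 0.88 M⁻¹ min⁻¹)
    scavenger + released group → scavenged by-product (k5 = 2.0 M⁻¹ min⁻¹)

I began with the first instants. By its forward rate alone, with the way back not counted and coupling partner as charged, substrate had a half-life of 0.73 min, shorter than the 25 min run. Open intermediate fell back at 11.1 min⁻¹, far faster than its onward 0.24 min⁻¹, so I held it at balance and put it near 8.53% of the substrate, reckoned on the charges. That made the step to target the rate-limiting step. Capture was a small extra: open intermediate had a half-life of 64 min by capture alone against 2.9 min by the forward step to target alone.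

For the middle I defined the drain number N as the balance constant of the joining step, times the summed first-order rates out of open intermediate (capture agent held at its charge), times the substrate charged, times the time: 0.594. Let x be the fraction of substrate charge reacted and b the equivalents of coupling partner, the limiting reagent. The second-order drain then integrates to ln[(1 − x)b/(b − x)] = (1 − b)N.

For the end, this gave me x = 34.2%. This was an estimate: it counted material held as open intermediate as still free, which overstated the drain, and it left that held material out of x, which understated the part reacted. My reckoning stopped at this first question.

The forecast gave 33.5% and 99.2%, its first figure a little below my 34.2%, on the grounds that open intermediate “stays close to its fast pre-equilibrium”.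

The flask gave 34.0% and 99.2%, so the forecast held.

Two things together, each a part, kept the flask at that figure: the way back from open intermediate and the time given. Without that way back the answer was 89.2%, and left for 250 min it was 78.8%. N grows with time, so there it stood at 5.94, and the closed form gave 80.1%. In the neighbour charged with 2.0 M of substrate, at the same equivalents and time, N was 0.991 and the form gave 45.9%. The computed answer there was 44.2%.

(The constants used here are made up, and the outcome is calculated.)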